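**Plan**

Numbering (lignan style): tetrahydrofuran ring O1–C7H(aryl)–C8H(C9H2OH)–C8'H–C9'H2. C7' is the carbinol carbon on C8'.
Enabling feature: the C7' oxygen sits 1,3 to C9' (the ring carbon next to O1), and the three ring substituents (aryl on C7, C9 on C8, C7' on C8') are all cis. The ring is therefore a furan that has taken up an aldehyde C=O across C8'=C9' on one face and H2 across C7=C8 on the other.
Cuts: C9'–H back to a C9'–O–C7' oxetane acetal and C9H2OH back to an ester. Then C7–H and C8–H back to C7=C8, then C7'–C8' together with O–C9' (aldehyde + furan), and last the C7–aryl bond (3-furoate + aryl bromide).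
Forward: furoate ester, C2 arylation, photocycloaddition (dearomatises the furan and fuses a temporary oxetane on it), hydrogenation (makes the tetrahydrofuran ring), hydride step (opens the oxetane, reduces the ester, removes the auxiliary), desilylation.
Stereochemistry: the 8-phenylmenthyl ester picks the furan face (C8', C9'). The exo rule of the photocycloaddition sets C7'. Convex-face hydrogenation of the bicycle sets C7 and C8.

Key step: step 5

Assumption: furoate 6 is taken to react from the conformer with the ester C=O s-cis to the furan C2=C3 bond, which puts the auxiliary phenyl ring over C3/C4 on one face; the enantiomer of 8-phenylmenthol used in step 1 decides which face, and the route is written for the one that leads to 10.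

**Step 1**
Reactants: 1 3-furoyl chloride; 2 8-phenylmenthol, used as whichever enantiomer delivers the (1R,5R,6S) photoadduct in step 5
Product: 3 8-phenylmenthyl furan-3-carboxylate
Conditions: Et3N, DMAP (cat.), CH2Cl2, 0 °C to rt
Reagents that add atoms: none
Why: DMAP-catalysed O-acylation of a hindered secondary alcohol by an acid chloride, in which the carbinol C–O bond is not touched, so the three stereocentres of the auxiliary are kept.

**Step 2**
Reactants: 4 4-bromo-2-methoxyphenol
Product: 5 (4-bromo-2-methoxyphenoxy)triisopropylsilane
Conditions: TIPSCl, imidazole, DMF, rt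
Reagents that add atoms: triisopropylsilyl chloride, CC(C)[Si](Cl)(C(C)C)C(C)C
Why: Imidazole-promoted silylation of a phenol, giving a bulky aryl silyl ether that should stand hot KOAc, light, hydrogenation and aluminium hydrides.

**Step 3**
Reactants: 3 8-phenylmenthyl furan-3-carboxylate; 5 (4-bromo-2-methoxyphenoxy)triisopropylsilane
Product: 6 8-phenylmenthyl 2-[3-methoxy-4-(triisopropylsilyloxy)phenyl]furan-3-carboxylate
Conditions: Pd(PPh3)4 (5 mol %), KOAc, toluene, 110 °C
Reagents that add atoms: none
Why: Palladium-catalysed direct C–H arylation, for which 3-carboalkoxyfurans are known to react at C2 (next to the ester) under these non-polar phosphine conditions, and to which ester and silyl ether are inert.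

**Step 4**
Reactants: 7 vanillin
Product: 8 3-methoxy-4-(triisopropylsilyloxy)benzaldehyde
Conditions: TIPSCl, imidazole, DMF, rt
Reagents that add atoms: triisopropylsilyl chloride, CC(C)[Si](Cl)(C(C)C)C(C)C
Why: Imidazole-promoted silylation of a phenol, which also weakens the para oxygen donor so that the aldehyde keeps usable n,π* triplet character and the later C7' benzylic position is less prone to ionise.

**Step 5**
Reactants: 6 8-phenylmenthyl 2-[3-methoxy-4-(triisopropylsilyloxy)phenyl]furan-3-carboxylate; 8 3-methoxy-4-(triisopropylsilyloxy)benzaldehyde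
Product: 10 exo photoadduct 8-phenylmenthyl (1R,5R,6S)-3,6-bis[3-methoxy-4-(triisopropylsilyloxy)phenyl]-2,7-dioxabicyclo[3.2.0]hept-3-ene-4-carboxylate, via triplet 1,4-biradical 9 (not isolated)
Conditions: hν (350 nm lamps, Pyrex), 8 (3 equiv), degassed benzene, 10 °C; chromatography on Et3N-washed SiO2 to remove the minor diastereomer
Reagents that add atoms: none
Why: Proposed new method: the closest known reaction type is the furan–carbonyl Paternò–Büchi photocycloaddition (the photochemical aldol equivalent), known for furan and for alkyl-, silyl- and stannylfurans with aromatic aldehydes, but not for a conjugated 2-aryl-3-furoate nor with facial control by an ester auxiliary on the furan. Mechanism: the n,π* triplet of 8 bonds through its electrophilic oxygen to the unsubstituted α-carbon C5 of the furan (C9') to give biradical 9 (benzylic radical at C7', oxa-allyl radical over C8'–C8–C7 extended into the C7 aryl ring), which after intersystem crossing combines at C8' and so forms C7'–C8'. Ring closure: only the oxetane closes, by radical–radical combination of the 1,4-biradical (formal [2+2], four-membered ring), and its fusion to the five-membered ring can only be cis, which ties the configuration of C9' to that of C8'. Stereocontrol: C8' (and with it C9') is set by the auxiliary, whose phenyl ring stacks on one face of the furoate and lies over C3/C4, so the aldehyde enters from the open face, while C7' is set by the exo rule of furan photoadducts, because the biradical closes with the aryl group turned away from the five-membered ring and from the ester on C8. Selectivity needed is site (C4=C5, not C2=C3), orientation (O to C5) and mono-addition: the aryl group blocks C2 and stabilises the biradical born from attack at C5, the ester makes C2=C3 electron-poor, and the C7=C8 bond left in 10 is tetrasubstituted and acceptor-substituted, so a second addition is not expected. Energy transfer from triplet 8 to the arylfuran chromophore is the competing channel, but the ring-locked arylfuran triplet has no rotation or cleavage open to it and should return 6 unchanged, costing photons and time rather than material.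

**Step 6**
Reactants: 10 exo photoadduct
Product: 11 8-phenylmenthyl (1R,3S,4R,5R,6S)-3,6-bis[3-methoxy-4-(triisopropylsilyloxy)phenyl]-2,7-dioxabicyclo[3.2.0]heptane-4-carboxylate (3-aryl and 4-ester endo; 6-aryl exo)
Conditions: H2 (10 bar), 5% Rh/Al2O3, EtOAc, rt
Reagents that add atoms: none
Why: Heterogeneous syn hydrogenation of the enol-ether double bond of a furan photoadduct, in which both hydrogens arrive on the convex face (the face of H8' and H9'), so the C7 aryl group and the C8 ester are pushed to the oxetane face (all-cis C7, C8, C8'), with Rh chosen over Pd to spare the benzylic C–O bonds.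

**Step 7**
Reactants: 11 saturated bicyclic ester
Product: 13 (S)-[(3S,4S,5S)-4-(hydroxymethyl)-5-[3-methoxy-4-(triisopropylsilyloxy)phenyl]tetrahydrofuran-3-yl][3-methoxy-4-(triisopropylsilyloxy)phenyl]methanol, via bicyclic alcohol 12 (not isolated)
Conditions: DIBAL-H (6 equiv), CH2Cl2, −78 °C to rt; then aq. potassium sodium tartrate
Reagents that add atoms: none
Why: Ester reduction followed by reductive acetal cleavage, in which DIBAL-H first turns the ester into C9H2OH and releases the auxiliary, then as a Lewis acidic hydride binds the more basic, strained oxetane oxygen, ionises C9'–O with relief of ring strain to the five-membered oxocarbenium ion and delivers hydride to C9', leaving the C7' oxygen as the carbinol and touching no stereocentre.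

**Step 8**
Reactants: 13 bis-TIPS ether of the target
Product: 14 target, (S)-(4-hydroxy-3-methoxyphenyl)[(3S,4S,5S)-5-(4-hydroxy-3-methoxyphenyl)-4-(hydroxymethyl)tetrahydrofuran-3-yl]methanol
Conditions: TBAF, AcOH (2.2 equiv each), THF, 0 °C
Reagents that add atoms: none
Why: Fluoride-mediated desilylation of aryl silyl ethers, buffered with acetic acid so that no free phenoxide para to a benzylic C–O bond persists and no stereocentre is put at risk.

**Compound list**

| No. | Name | SMILES | Role |
|---|---|---|---|
| 1 | 3-furoyl chloride | O=C(Cl)c1ccoc1 | starting material |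
| 2 | 8-phenylmenthol, 5-methyl-2-(2-phenylpropan-2-yl)cyclohexan-1-ol (one enantiomer; the structures of 2 and its esters do not show the hand of the auxiliary) | CC1CCC(C(C)(C)c2ccccc2)C(O)C1 | starting material |
| 3 | 8-phenylmenthyl furan-3-carboxylate | O=C(OC1CC(C)CCC1C(C)(C)c1ccccc1)c1ccoc1 | intermediate |
| 4 | 4-bromo-2-methoxyphenol | COc1cc(Br)ccc1O | starting material |
| 5 | (4-bromo-2-methoxyphenoxy)triisopropylsilane | COc1cc(Br)ccc1O[Si](C(C)C)(C(C)C)C(C)C | intermediate |
| 6 | 8-phenylmenthyl 2-[3-methoxy-4-(triisopropylsilyloxy)phenyl]furan-3-carboxylate | COc1cc(-c2occc2C(=O)OC2CC(C)CCC2C(C)(C)c2ccccc2)ccc1O[Si](C(C)C)(C(C)C)C(C)C | intermediate |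
| 7 | vanillin | COc1cc(C=O)ccc1O | starting material |
| 8 | 3-methoxy-4-(triisopropylsilyloxy)benzaldehyde | COc1cc(C=O)ccc1O[Si](C(C)C)(C(C)C)C(C)C | intermediate |
| 9 | triplet 1,4-biradical (aldehyde O bonded to furan C5; radical centres at C7' and C8') | COc1cc([CH]O[C@@H]2OC(c3ccc(O[Si](C(C)C)(C(C)C)C(C)C)c(OC)c3)=C(C(=O)OC3CC(C)CCC3C(C)(C)c3ccccc3)[CH]2)ccc1O[Si](C(C)C)(C(C)C)C(C)C | intermediate |
| 10 | 8-phenylmenthyl (1R,5R,6S)-3,6-bis[3-methoxy-4-(triisopropylsilyloxy)phenyl]-2,7-dioxabicyclo[3.2.0]hept-3-ene-4-carboxylate (cis-fused, 6-aryl exo) | COc1cc([C@H]2O[C@@H]3OC(c4ccc(O[Si](C(C)C)(C(C)C)C(C)C)c(OC)c4)=C(C(=O)OC4CC(C)CCC4C(C)(C)c4ccccc4)[C@H]23)ccc1O[Si](C(C)C)(C(C)C)C(C)C | intermediate |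
| 11 | 8-phenylmenthyl (1R,3S,4R,5R,6S)-3,6-bis[3-methoxy-4-(triisopropylsilyloxy)phenyl]-2,7-dioxabicyclo[3.2.0]heptane-4-carboxylate | COc1cc([C@H]2O[C@@H]3O[C@H](c4ccc(O[Si](C(C)C)(C(C)C)C(C)C)c(OC)c4)[C@H](C(=O)OC4CC(C)CCC4C(C)(C)c4ccccc4)[C@H]23)ccc1O[Si](C(C)C)(C(C)C)C(C)C | intermediate |
| 12 | [(1R,3S,4S,5R,6S)-3,6-bis[3-methoxy-4-(triisopropylsilyloxy)phenyl]-2,7-dioxabicyclo[3.2.0]heptan-4-yl]methanol | COc1cc([C@H]2O[C@@H]3O[C@H](c4ccc(O[Si](C(C)C)(C(C)C)C(C)C)c(OC)c4)[C@H](CO)[C@H]23)ccc1O[Si](C(C)C)(C(C)C)C(C)C | intermediate |
| 13 | (S)-[(3S,4S,5S)-4-(hydroxymethyl)-5-[3-methoxy-4-(triisopropylsilyloxy)phenyl]tetrahydrofuran-3-yl][3-methoxy-4-(triisopropylsilyloxy)phenyl]methanol | COc1cc([C@@H](O)[C@@H]2CO[C@H](c3ccc(O[Si](C(C)C)(C(C)C)C(C)C)c(OC)c3)[C@@H]2CO)ccc1O[Si](C(C)C)(C(C)C)C(C)C | intermediate |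
| 14 | (S)-(4-hydroxy-3-methoxyphenyl)[(3S,4S,5S)-5-(4-hydroxy-3-methoxyphenyl)-4-(hydroxymethyl)tetrahydrofuran-3-yl]methanol | COc1cc([C@@H](O)[C@@H]2CO[C@H](c3ccc(O)c(OC)c3)[C@@H]2CO)ccc1O | target |

Total step count: 8. Longest linear sequence: 6 (steps 1, 3, 5, 6, 7, 8).

**Steps most likely to fail**

**First, step 5 (labelled).**
- What may go wrong: energy transfer from the excited aldehyde to the arylfuran chromophore, and light absorption by 6, may outrun bond formation. The electron-rich aldehyde may react sluggishly from a π,π*-like triplet. Facial selection by the auxiliary may be poor.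
- The fallback uses known chemistry and brings the aryl group in after the photochemical event. It sets out from 3 and comes back at 10.
- Compound 3 is magnesiated at C2 (TMPMgCl·LiCl, THF, −25 °C) and quenched with Bu3SnCl to give 8-phenylmenthyl 2-(tributylstannyl)furan-3-carboxylate F1, which has no styrene-type chromophore.
- 2-Stannylfurans are known to take up aromatic aldehydes at the unsubstituted double bond. Irradiation with 8 as in step 5 should therefore give the exo vinylstannane photoadduct F2, whose auxiliary-derived diastereomers are separated by chromatography.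
- Stille coupling of F2 with 5 (Pd(PPh3)4, CuI cat., DMF, 60 °C) should give 10.

**Second, step 6.**
- What may go wrong: slow uptake at the tetrasubstituted double bond, whose convex face is partly covered by the auxiliary. Ring hydrogenation of the arenes on rhodium and hydrogenolysis of the benzylic C–O bonds are also possible.
- The fallback removes the auxiliary first and changes to a directed homogeneous reduction. It sets out from 10 and comes back at 12.
- LiAlH4 (Et2O, 0 °C) should reduce the vinylogous carbonate to the allylic alcohol [(1R,5R,6S)-3,6-bis[3-methoxy-4-(triisopropylsilyloxy)phenyl]-2,7-dioxabicyclo[3.2.0]hept-3-en-4-yl]methanol F3.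
- Hydroxyl-directed hydrogenation ([Ir(cod)(PCy3)(py)]PF6, H2, CH2Cl2, rt) should then deliver hydrogen on the only open (convex) face to give 12.
- Compound 12 is isolated here and opened with DIBAL-H as in the second half of step 7.

**Third, step 7.**
- What may go wrong: ionisation at the benzylic C7'–O bond instead of the acetal C9'–O bond, with loss of the C7' oxygen. The opened zwitterion may also fragment back to aldehyde and enol ether before hydride transfer.
- The fallback replaces hydride capture of a cation by a radical reduction. It sets out from 11 and comes back at 13.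
- LiAlH4 (THF, 0 °C) gives 12, which is isolated.
- Mild thiolysis of the strained acetal (PhSH, PPTS cat., CH2Cl2, 0 °C) should give the C9' phenylthio derivative of 13 F4. It is drawn as the expected anomer trans to the C8' substituent, and this centre is lost in the next operation.
- Radical desulfurisation (Bu3SnH, AIBN, toluene, 80 °C) should give 13.

**Further compounds**
F1 | step 5 | 8-phenylmenthyl 2-(tributylstannyl)furan-3-carboxylate | CCCC[Sn](CCCC)(CCCC)c1occc1C(=O)OC1CC(C)CCC1C(C)(C)c1ccccc1
F2 | step 5 | 8-phenylmenthyl (1R,5R,6S)-6-[3-methoxy-4-(triisopropylsilyloxy)phenyl]-3-(tributylstannyl)-2,7-dioxabicyclo[3.2.0]hept-3-ene-4-carboxylate | COc1cc([C@H]2O[C@@H]3OC([Sn](CCCC)(CCCC)CCCC)=C(C(=O)OC4CC(C)CCC4C(C)(C)c4ccccc4)[C@H]23)ccc1O[Si](C(C)C)(C(C)C)C(C)C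
F3 | step 6 | [(1R,5R,6S)-3,6-bis[3-methoxy-4-(triisopropylsilyloxy)phenyl]-2,7-dioxabicyclo[3.2.0]hept-3-en-4-yl]methanol | COc1cc([C@H]2O[C@@H]3OC(c4ccc(O[Si](C(C)C)(C(C)C)C(C)C)c(OC)c4)=C(CO)[C@H]23)ccc1O[Si](C(C)C)(C(C)C)C(C)C
F4 | step 7 | C9' phenylthio derivative of 13 (SPh trans to the C8' substituent) | COc1cc([C@@H](O)[C@@H]2[C@@H](Sc3ccccc3)O[C@H](c3ccc(O[Si](C(C)C)(C(C)C)C(C)C)c(OC)c3)[C@@H]2CO)ccc1O[Si](C(C)C)(C(C)C)C(C)C
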